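**Plan**

- Retrosynthesis: the three benzyl ethers and the 4'-O-methyl group come off first. Ring B is then cut at C1'–C2' and C5'–C6' into a 2-ethynylchromone and an oxygenated butadiene. The alkyne is cut at its bond to C2, ring C at O1–C2 and C2–C3 (a one-carbon formamide-acetal unit), and the ketone at the aryl–CO bond.
- Enabling feature: ring B carries oxygen on C2', C4' and C5' and hydrogen on C3' and C6'. This is the imprint of a 1,1,3,4-tetraoxygenated butadiene laid across a C1'–C6' alkyne, with one ketal methoxy group leaving as methanol on aromatisation.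
- Forward order: ring A is dressed on 1,3,5-tris(benzyloxy)benzene (dibromination, methoxylation, acylation, ortho-debenzylation). Ring C closes by enaminone cyclisation, and C2 is zincated, iodinated and alkynylated. Ring B is grown last by Diels–Alder reaction and aromatisation, followed by O-methylation and hydrogenolysis.
- Stereochemistry: the target has no stereocentre. The only geometric element on the way, the Z enol ether of the diene, comes from chelate-controlled enolisation, and the transient C5' centre of the cycloadduct disappears on aromatisation.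

Key step: step 11

Assumption: compounds 1, 4, 11, 14 and 15 are bought, and the three hydroxyl groups that are free in the target (O5, O7, O5') are carried as benzyl ethers so that one hydrogenolysis releases them together.

**Route**

Step 1
Reactants: 1 1,3,5-tris(benzyloxy)benzene
Product: 2 1,3,5-tris(benzyloxy)-2,4-dibromobenzene
Conditions: NBS (2.05 equiv), CH2Cl2, 0 °C, dark
Reagents that add atoms: N-bromosuccinimide, O=C1CCC(=O)N1Br
Why: Electrophilic aromatic bromination of a phloroglucinol triether should stop at the dibromide set by the stoichiometry, because each bromine lowers the reactivity of the central ring and the benzyl rings are far less activated.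

Step 2
Reactants: 2 1,3,5-tris(benzyloxy)-2,4-dibromobenzene
Product: 3 1,3,5-tris(benzyloxy)-2,4-dimethoxybenzene
Conditions: NaOMe, CuI (cat.), MeOH–DMF, 110 °C
Reagents that add atoms: sodium methoxide, [Na+].[O-]C
Why: Ullmann-type copper-catalysed methoxylation replaces bromine on electron-rich, alkoxy-flanked arenes by methoxide, and aryl benzyl ethers should be inert to methoxide under these conditions.

Step 3
Reactants: 3 1,3,5-tris(benzyloxy)-2,4-dimethoxybenzene; 4 methoxyacetyl chloride
Product: 5 2-methoxy-1-[2,4,6-tris(benzyloxy)-3,5-dimethoxyphenyl]ethan-1-one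
Conditions: SnCl4, CH2Cl2, −40 → 0 °C
Reagents that add atoms: none
Why: Friedel–Crafts acylation can only occur at the single free ring position, which is ortho or para to all three benzyloxy groups, and any ortho-debenzylated ketone formed under the Lewis acid is simply the product of step 4.

Step 4
Reactants: 5 2-methoxy-1-[2,4,6-tris(benzyloxy)-3,5-dimethoxyphenyl]ethan-1-one
Product: 6 1-[4,6-bis(benzyloxy)-2-hydroxy-3,5-dimethoxyphenyl]-2-methoxyethan-1-one
Conditions: MgBr2·OEt2, toluene–Et2O, 70 °C; then dilute aq. HCl
Reagents that add atoms: none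
Why: In this chelation-controlled ether cleavage, MgBr2 bound between the ketone and an ortho benzyloxy oxygen delivers bromide to that benzyl group only; the two ortho ethers are equivalent by symmetry, the magnesium phenoxide chelate formed shields the second one, and the para benzyl ether has no carbonyl neighbour.

Step 5
Reactants: 6 1-[4,6-bis(benzyloxy)-2-hydroxy-3,5-dimethoxyphenyl]-2-methoxyethan-1-one
Product: 8 5,7-bis(benzyloxy)-3,6,8-trimethoxy-4H-chromen-4-one, via enaminone 7 (not isolated)
Conditions: Me2NCH(OMe)2, toluene, 100 °C; then AcOH, 60 °C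
Reagents that add atoms: N,N-dimethylformamide dimethyl acetal, COC(OC)N(C)C
Why: In the enaminone route to chromones, the methylene next to the ketone condenses with the formamide acetal, and the phenol then adds to the enamine carbon and expels dimethylamine, closing ring C with C2 unsubstituted and the methoxy group on C3.

Step 6
Reactants: 8 5,7-bis(benzyloxy)-3,6,8-trimethoxy-4H-chromen-4-one
Product: 10 5,7-bis(benzyloxy)-2-iodo-3,6,8-trimethoxy-4H-chromen-4-one, via chromon-2-ylzinc chloride 9 (not isolated)
Conditions: TMPZnCl·LiCl (TMP = 2,2,6,6-tetramethylpiperidin-1-yl), THF, 25 °C; then I2, 0 °C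
Reagents that add atoms: iodine, [I][I]
Why: Directed zincation should take C2–H, the only sp2 C–H of the molecule and acidified by O1, the C3 methoxy group and the vinylogous carbonyl, while the mild zinc amide leaves ketone and benzyl ethers alone; iodinolysis of the C–Zn bond then gives the iodide.

Step 7
Reactants: 10 5,7-bis(benzyloxy)-2-iodo-3,6,8-trimethoxy-4H-chromen-4-one; 11 trimethylsilylacetylene
Product: 12 5,7-bis(benzyloxy)-3,6,8-trimethoxy-2-[(trimethylsilyl)ethynyl]-4H-chromen-4-one
Conditions: PdCl2(PPh3)2 (cat.), CuI (cat.), Et3N, THF, rt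
Reagents that add atoms: none
Why: Sonogashira coupling should be easy because the 2-iodochromone is a vinylogous acyl iodide that undergoes oxidative addition readily, and the tertiary amine base cannot displace iodide by addition–elimination.

Step 8
Reactants: 12 5,7-bis(benzyloxy)-3,6,8-trimethoxy-2-[(trimethylsilyl)ethynyl]-4H-chromen-4-one
Product: 13 5,7-bis(benzyloxy)-2-ethynyl-3,6,8-trimethoxy-4H-chromen-4-one
Conditions: Bu4NF, AcOH, THF, 0 °C
Reagents that add atoms: none
Why: Fluoride-induced protodesilylation of the alkynylsilane is fast, and the acetic acid buffer keeps basic species from adding in conjugate fashion to the electrophilic ynenone.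

Step 9
Reactants: 14 benzyloxyacetyl chloride; 15 1,1-dimethoxyethene
Product: 16 1-(benzyloxy)-4,4-dimethoxybut-3-en-2-one
Conditions: 15 (2.2 equiv), Et2O, 0 °C → rt
Reagents that add atoms: none
Why: C-Acylation of a ketene acetal by an acid chloride gives the push–pull β-keto ketene acetal, the second equivalent of ketene acetal taking up the HCl as methyl acetate and chloromethane so that no amine base (which could form benzyloxyketene) is needed.

Step 10
Reactants: 16 1-(benzyloxy)-4,4-dimethoxybut-3-en-2-one
Product: 18 (3Z)-4-(benzyloxy)-1,1-dimethoxy-3-(trimethylsilyloxy)buta-1,3-diene, via lithium Z-enolate 17 (not isolated)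
Conditions: LiN(iPr)2, THF, −78 °C; then Me3SiCl, −78 °C → rt, non-aqueous work-up
Reagents that add atoms: chlorotrimethylsilane, C[Si](C)(C)Cl
Why: In this silyl enol ether formation, kinetic deprotonation of the only enolisable position (the CH2 between ketone and benzyloxy group) through a lithium chelate of the carbonyl and ether oxygens should give the Z enolate, which is trapped on oxygen; the Z geometry puts the benzyloxy group on the outside of the diene, as the cycloaddition requires.

Step 11
Reactants: 13 5,7-bis(benzyloxy)-2-ethynyl-3,6,8-trimethoxy-4H-chromen-4-one; 18 (3Z)-4-(benzyloxy)-1,1-dimethoxy-3-(trimethylsilyloxy)buta-1,3-diene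
Product: 21 5,7-bis(benzyloxy)-2-[5-(benzyloxy)-4-hydroxy-2-methoxyphenyl]-3,6,8-trimethoxy-4H-chromen-4-one, via cyclohexadiene ketal 19 (not isolated), via aryl silyl ether 20 (not isolated)
Conditions: 18 (3 equiv), toluene, 110 °C, sealed tube; then dilute aq. HCl, THF, rt
Reagents that add atoms: none
Why: Proposed new method: diene 18 is a vinylogous ketene acetal whose benzyloxy-bearing terminus (diene C4) carries the largest HOMO coefficient, and the terminal alkyne carbon of 13 is the δ-position of the ynenone C≡C–C2=C3–C4=O and carries the largest LUMO coefficient, so an asynchronous normal-demand (4+2) cycloaddition (in the polar limit a vinylogous Mukaiyama–Michael addition followed by collapse of the allenolate onto the dimethoxycarbenium end) should give cyclohexadiene 19. The closest known reaction type is the Diels–Alder reaction and aromatisation of 1,1-dialkoxy-3-silyloxybutadienes with alkynyl ketones and esters, which delivers resorcinol monoethers; an alkyne activated only through a vinylogous chromone carbonyl, and a diene with a fourth oxygen on C4, have not been used in it. Ring B closes in the intermolecular (4+2) mode, C5'–C6' and C1'–C2' coming from one diene–dienophile pair, and 19 can aromatise in one way only, by 1,4-loss of methanol from the ketal carbon C2' and C5'–H, since C2' has no hydrogen that could leave with benzyl alcohol. No stereocentre is set, because the C5' centre of 19 is destroyed on aromatisation. The step needs regioselectivity (methoxy to C2', benzyloxy to C5') and chemoselectivity for the alkyne over C2=C3; the first follows from the matched polarisation just described, the second from C2=C3 being tetrasubstituted and deactivated by O1 and the C3 methoxy group while the terminal alkyne is unhindered. Dilute acid then cleaves aryl silyl ether 20 and completes any unfinished loss of methanol, giving phenol 21.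

Step 12
Reactants: 21 5,7-bis(benzyloxy)-2-[5-(benzyloxy)-4-hydroxy-2-methoxyphenyl]-3,6,8-trimethoxy-4H-chromen-4-one
Product: 22 5,7-bis(benzyloxy)-2-[5-(benzyloxy)-2,4-dimethoxyphenyl]-3,6,8-trimethoxy-4H-chromen-4-one
Conditions: MeI, K2CO3, acetone, 56 °C
Reagents that add atoms: iodomethane, IC
Why: Williamson ether synthesis should be clean because the 4'-hydroxyl is the only free hydroxyl group in the molecule.

Step 13
Reactants: 22 5,7-bis(benzyloxy)-2-[5-(benzyloxy)-2,4-dimethoxyphenyl]-3,6,8-trimethoxy-4H-chromen-4-one
Product: 23 5,7-dihydroxy-2-(5-hydroxy-2,4-dimethoxyphenyl)-3,6,8-trimethoxy-4H-chromen-4-one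
Conditions: H2 (1 atm), Pd/C, EtOAc–MeOH, rt
Reagents that add atoms: none
Why: Catalytic hydrogenolysis removes the three aryl benzyl ethers together, while the tetrasubstituted, conjugated C2=C3 bond of the flavone and the methyl ethers should not react at ambient pressure and temperature.

**Compound list**

1 | 1,3,5-tris(benzyloxy)benzene | c1ccc(COc2cc(OCc3ccccc3)cc(OCc3ccccc3)c2)cc1 | starting material
2 | 1,3,5-tris(benzyloxy)-2,4-dibromobenzene | Brc1c(OCc2ccccc2)cc(OCc2ccccc2)c(Br)c1OCc1ccccc1 | intermediate
3 | 1,3,5-tris(benzyloxy)-2,4-dimethoxybenzene | COc1c(OCc2ccccc2)cc(OCc2ccccc2)c(OC)c1OCc1ccccc1 | intermediate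
4 | methoxyacetyl chloride | COCC(Cl)=O | starting material
5 | 2-methoxy-1-[2,4,6-tris(benzyloxy)-3,5-dimethoxyphenyl]ethan-1-one | COCC(=O)c1c(OCc2ccccc2)c(OC)c(OCc2ccccc2)c(OC)c1OCc1ccccc1 | intermediate
6 | 1-[4,6-bis(benzyloxy)-2-hydroxy-3,5-dimethoxyphenyl]-2-methoxyethan-1-one | COCC(=O)c1c(O)c(OC)c(OCc2ccccc2)c(OC)c1OCc1ccccc1 | intermediate
7 | (Z)-1-[4,6-bis(benzyloxy)-2-hydroxy-3,5-dimethoxyphenyl]-3-(dimethylamino)-2-methoxyprop-2-en-1-one | CO/C(=C\N(C)C)C(=O)c1c(O)c(OC)c(OCc2ccccc2)c(OC)c1OCc1ccccc1 | intermediate (not isolated)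
8 | 5,7-bis(benzyloxy)-3,6,8-trimethoxy-4H-chromen-4-one | COc1coc2c(OC)c(OCc3ccccc3)c(OC)c(OCc3ccccc3)c2c1=O | intermediate
9 | [5,7-bis(benzyloxy)-3,6,8-trimethoxy-4-oxo-4H-chromen-2-yl]zinc chloride (LiCl complex) | COc1c([Zn]Cl)oc2c(OC)c(OCc3ccccc3)c(OC)c(OCc3ccccc3)c2c1=O | intermediate (not isolated)
10 | 5,7-bis(benzyloxy)-2-iodo-3,6,8-trimethoxy-4H-chromen-4-one | COc1c(I)oc2c(OC)c(OCc3ccccc3)c(OC)c(OCc3ccccc3)c2c1=O | intermediate
11 | trimethylsilylacetylene | C#C[Si](C)(C)C | starting material
12 | 5,7-bis(benzyloxy)-3,6,8-trimethoxy-2-[(trimethylsilyl)ethynyl]-4H-chromen-4-one | COc1c(C#C[Si](C)(C)C)oc2c(OC)c(OCc3ccccc3)c(OC)c(OCc3ccccc3)c2c1=O | intermediate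
13 | 5,7-bis(benzyloxy)-2-ethynyl-3,6,8-trimethoxy-4H-chromen-4-one | C#Cc1oc2c(OC)c(OCc3ccccc3)c(OC)c(OCc3ccccc3)c2c(=O)c1OC | intermediate
14 | benzyloxyacetyl chloride | O=C(Cl)COCc1ccccc1 | starting material
15 | 1,1-dimethoxyethene | C=C(OC)OC | starting material
16 | 1-(benzyloxy)-4,4-dimethoxybut-3-en-2-one | COC(OC)=CC(=O)COCc1ccccc1 | intermediate
17 | lithium (Z)-1-(benzyloxy)-4,4-dimethoxybuta-1,3-dien-2-olate | COC(OC)=C/C(O[Li])=C/OCc1ccccc1 | intermediate (not isolated)
18 | (3Z)-4-(benzyloxy)-1,1-dimethoxy-3-(trimethylsilyloxy)buta-1,3-diene | COC(OC)=C/C(O[Si](C)(C)C)=C/OCc1ccccc1 | intermediate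
19 | 5,7-bis(benzyloxy)-2-[3-(benzyloxy)-6,6-dimethoxy-4-(trimethylsilyloxy)cyclohexa-1,4-dien-1-yl]-3,6,8-trimethoxy-4H-chromen-4-one (racemic) | COC1(OC)C=C(O[Si](C)(C)C)C(OCc2ccccc2)C=C1c1oc2c(OC)c(OCc3ccccc3)c(OC)c(OCc3ccccc3)c2c(=O)c1OC | intermediate (not isolated)
20 | 5,7-bis(benzyloxy)-2-[5-(benzyloxy)-2-methoxy-4-(trimethylsilyloxy)phenyl]-3,6,8-trimethoxy-4H-chromen-4-one | COc1cc(O[Si](C)(C)C)c(OCc2ccccc2)cc1-c1oc2c(OC)c(OCc3ccccc3)c(OC)c(OCc3ccccc3)c2c(=O)c1OC | intermediate (not isolated)
21 | 5,7-bis(benzyloxy)-2-[5-(benzyloxy)-4-hydroxy-2-methoxyphenyl]-3,6,8-trimethoxy-4H-chromen-4-one | COc1cc(O)c(OCc2ccccc2)cc1-c1oc2c(OC)c(OCc3ccccc3)c(OC)c(OCc3ccccc3)c2c(=O)c1OC | intermediate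
22 | 5,7-bis(benzyloxy)-2-[5-(benzyloxy)-2,4-dimethoxyphenyl]-3,6,8-trimethoxy-4H-chromen-4-one | COc1cc(OC)c(OCc2ccccc2)cc1-c1oc2c(OC)c(OCc3ccccc3)c(OC)c(OCc3ccccc3)c2c(=O)c1OC | intermediate
23 | 5,7-dihydroxy-2-(5-hydroxy-2,4-dimethoxyphenyl)-3,6,8-trimethoxy-4H-chromen-4-one | COc1cc(OC)c(-c2oc3c(OC)c(O)c(OC)c(O)c3c(=O)c2OC)cc1O | target

**Step count and risks**

Total step count: 13. Longest linear sequence: 11 steps (from 1 to 23 through steps 1–8 and 11–13); the diene branch contributes steps 9 and 10.

Steps most likely to fail: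

1. Step 11 (the proposed new method). The alkyne is activated only through the vinylogous chromone carbonyl, so cycloaddition may be slower than thermal decomposition or desilylation of diene 18, or than conjugate addition of the diene at C2 of the chromone; some leakage to the reversed regiochemistry is also possible. The fallback, which uses known chemistry, attaches ring B as a finished arene instead of building it. 2,4-Dimethoxyphenol would be benzylated (BnBr, K2CO3, DMF) to 1-(benzyloxy)-2,4-dimethoxybenzene F1. Iodination (N-iodosuccinimide, cat. CF3CO2H, MeCN) at the position para to the C2 methoxy group should then give 1-(benzyloxy)-5-iodo-2,4-dimethoxybenzene F2. The fallback sets out from chromone 8: zincation as in step 6 gives 9, and Negishi coupling of 9 with F2 (Pd(PPh3)4 cat., THF, 50 °C) should give 22 directly. The route is rejoined at 22, one step before the target, and steps 7–12 are bypassed.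

2. Step 2. Each bromine is flanked by two benzyloxy groups, so hydrodebromination may compete with substitution and the second exchange may stall. The fallback introduces the two oxygens by formylation and oxidation and runs from 1 to 3. Vilsmeier–Haack formylation of 1 (POCl3, DMF) should give 2,4,6-tris(benzyloxy)benzaldehyde F3. Dakin oxidation (H2O2, cat. H2SO4, MeOH) would convert it into 2,4,6-tris(benzyloxy)phenol F4, and MeI/K2CO3 into 1,3,5-tris(benzyloxy)-2-methoxybenzene F5. A second pass through the same three operations follows: formylation at either of the two equivalent free positions to 2,4,6-tris(benzyloxy)-3-methoxybenzaldehyde F6, Dakin oxidation to 2,4,6-tris(benzyloxy)-3-methoxyphenol F7, and O-methylation. This arrives at 3, where the route continues with step 3.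

3. Step 3. The Lewis acid may strip or migrate benzyl groups faster than the acyl cation attacks the position flanked by two benzyloxy groups. The fallback replaces electrophilic acylation by acylation of an aryl-metal and runs from 3 to 5. Bromination of 3 (NBS, MeCN, 0 °C) should give 1,3,5-tris(benzyloxy)-2-bromo-4,6-dimethoxybenzene F8. Bromine–lithium exchange (n-BuLi, THF, −78 °C) would give [2,4,6-tris(benzyloxy)-3,5-dimethoxyphenyl]lithium F9, which is acylated with N,2-dimethoxy-N-methylacetamide and quenched with dilute aq. HCl to give ketone 5, where the route continues with step 4.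

**Further compounds**

F1 | step 11 | 1-(benzyloxy)-2,4-dimethoxybenzene | COc1ccc(OCc2ccccc2)c(OC)c1
F2 | step 11 | 1-(benzyloxy)-5-iodo-2,4-dimethoxybenzene | COc1cc(OC)c(OCc2ccccc2)cc1I
F3 | step 2 | 2,4,6-tris(benzyloxy)benzaldehyde | O=Cc1c(OCc2ccccc2)cc(OCc2ccccc2)cc1OCc1ccccc1
F4 | step 2 | 2,4,6-tris(benzyloxy)phenol | Oc1c(OCc2ccccc2)cc(OCc2ccccc2)cc1OCc1ccccc1
F5 | step 2 | 1,3,5-tris(benzyloxy)-2-methoxybenzene | COc1c(OCc2ccccc2)cc(OCc2ccccc2)cc1OCc1ccccc1
F6 | step 2 | 2,4,6-tris(benzyloxy)-3-methoxybenzaldehyde | COc1c(OCc2ccccc2)cc(OCc2ccccc2)c(C=O)c1OCc1ccccc1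
F7 | step 2 | 2,4,6-tris(benzyloxy)-3-methoxyphenol | COc1c(OCc2ccccc2)cc(OCc2ccccc2)c(O)c1OCc1ccccc1
F8 | step 3 | 1,3,5-tris(benzyloxy)-2-bromo-4,6-dimethoxybenzene | COc1c(OCc2ccccc2)c(Br)c(OCc2ccccc2)c(OC)c1OCc1ccccc1
F9 | step 3 | [2,4,6-tris(benzyloxy)-3,5-dimethoxyphenyl]lithium | [Li]c1c(OCc2ccccc2)c(OC)c(OCc2ccccc2)c(OC)c1OCc1ccccc1
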